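**Plan**
- Retrosynthesis: the enyne is cut at C3=C4 (cross-metathesis) and the chlorohydrin at C5–C6 (chloroallylboration). The ring oxygen O1 is taken out between C7 and C13 (Baeyer–Villiger transform), leaving a cycloheptanone C7–C13, whose C8–C9 and C12–C13 bonds are cut by a (4+3) transform into an ethyl-substituted oxyallyl cation (C8–C7–C13) and 3-methoxyfuran (C9–C12).
- Enabling feature: O1 sits between C7 and C13 (ketone retron), while sp2 C9 and Br-bearing C12 are 1,4-related like the α-carbons of a furan, with Cl-bearing C10 as its β-carbon. The furan oxygen bridges C9/C12 temporarily: its C12–O bond becomes the C12 stereocentre, and its C9–O bond is the α-alkoxy-ketone bond cleaved by SmI2 to fix C9=C10(Cl).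
- Forward: (4+3) gives the oxa-bridged cycloheptenone; chiral ketal; Baeyer–Villiger gives the bridged eight-membered lactone; methylenation/hydroboration sets C7; SmI2 opens the bridge to the oxocene enol triflate, then vinyl chloride; C12 OH to Br; side chain last.
- Stereochemistry: C9/C12 cis and C13 (ethyl anti to the bridge) from the cycloaddition plus base equilibration; absolute configuration by resolution as the (2R,3R)-butanediol ketal; C7 by hydroboration on the bicyclic template; C12–Br by two inversions (Mitsunobu, Appel); C5/C6 by reagent-controlled (Z)-γ-chloroallylboration; 3Z by enyne cross-metathesis.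

Key step: step 1

Assumption: 1 and 2 are taken as catalogue compounds; 4 is racemic with the relative configuration drawn, and every compound from 6 on is a single enantiomer. Atom labels C1–C15 are those of the target chain (C7 and C13 flank the ring oxygen).

Step 1
Reactants: 1 3-chloropentan-2-one; 2 3-methoxyfuran
Product: 4 rac-(1S,2R,5S)-2-ethyl-6-methoxy-8-oxabicyclo[3.2.1]oct-6-en-3-one, via oxyallyl zwitterion 3 (not isolated)
Conditions: Et3N, LiClO4, Et2O, rt (2 in excess)
Reagents that add atoms: none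
Why: Et3N/LiClO4 should enolise 1 towards its methyl group and ionise chloride to give the 1-ethyl-2-oxyallyl cation 3, which adds across C2/C5 of furan 2 in a (4+3) cycloaddition (four-carbon diene plus three-carbon allyl cation) that forms C8–C9 and C12–C13 in one operation; the closest known reaction type is the base-mediated oxyallyl–furan cycloaddition of α-chloro ketones. The seven-membered carbocycle closes by the cycloaddition itself, suprafacial on both partners through a compact transition state; in the stepwise limit the second bond is a seven-membered enolate-onto-oxocarbenium closure that keeps the C10=C11 enol ether inside the ring. C9 and C12 become cis because both bonds form on one face of the planar furan. The C13 ethyl group ends equatorial, anti to the oxygen bridge, through the compact transition state of the Z-configured cation and through Et3N equilibration of any axial epimer at this enolisable centre, so both epimers converge; the adduct is racemic. The step needs head-to-tail regioselectivity, which the 3-methoxy group should secure by making furan C2 the most nucleophilic carbon, so that it bonds first to the unhindered CH2 terminus and keeps methoxy and ethyl apart.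

Step 2
Reactants: 4 rac-(1S,2R,5S)-2-ethyl-6-methoxy-8-oxabicyclo[3.2.1]oct-6-en-3-one; 5 (2R,3R)-butane-2,3-diol
Product: 6 (1S,2R,5S)-2-ethyl-8-oxabicyclo[3.2.1]octane-3,6-dione 6-[(2R,3R)-butane-2,3-diyl] ketal
Conditions: 5 (slight excess), PPTS (cat.), CH2Cl2, rt; chromatographic separation of the two diastereomeric ketals
Reagents that add atoms: none
Why: Acid-catalysed addition of the diol to the enol ether with loss of methanol (transketalisation) masks the C10 carbonyl as a dioxolane, and because the diol is enantiopure the two enantiomers of 4 should give two diastereomeric ketals, of which 6 is isolated by chromatography (classical resolution; the spiro carbon of a C2-symmetric ketal is non-stereogenic, so only two diastereomers arise and at most half of the material is carried on).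

Step 3
Reactants: 6 (1S,2R,5S)-ketal ketone
Product: 7 (1S,2R,6S)-2-ethyl-3,9-dioxabicyclo[4.2.1]nonane-4,7-dione 7-[(2R,3R)-butane-2,3-diyl] ketal
Conditions: mCPBA, NaHCO3, CH2Cl2, 0 °C to rt
Reagents that add atoms: 3-chloroperoxybenzoic acid (mCPBA), OOC(=O)c1cccc(Cl)c1
Why: Baeyer–Villiger oxidation, in which the more substituted ethyl-bearing C13 should migrate in preference to the C8 methylene and with retention, inserting O1 between C7 and C13 to give the bridged eight-membered lactone.

Step 4
Reactants: 7 bridged lactone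
Product: 8 (1S,2R,6S)-2-ethyl-4-methylidene-3,9-dioxabicyclo[4.2.1]nonan-7-one (2R,3R)-butane-2,3-diyl ketal
Conditions: Cp2TiMe2, toluene, 70 °C, dark
Reagents that add atoms: dimethyltitanocene, [CH3-].[CH3-].[cH-]1cccc1.[cH-]1cccc1.[Ti+4]
Why: Petasis methylenation of the lactone carbonyl (titanium methylidene, oxatitanacyclobutane, cycloreversion) should give the exocyclic enol ether under non-basic conditions that leave the ketal and all stereocentres untouched.

Step 5
Reactants: 8 exocyclic enol ether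
Product: 10 [(1S,2R,4R,6S)-2-ethyl-7,7-[(2R,3R)-butane-2,3-diyldioxy]-3,9-dioxabicyclo[4.2.1]nonan-4-yl]methanol, via B-alkyl-9-borabicyclononane 9 (not isolated)
Conditions: 9-BBN, THF, 0 °C to rt; then NaOH, H2O2, 0 °C
Reagents that add atoms: hydrogen peroxide, OO
Why: Hydroboration–oxidation of the enol ether should place boron on the terminal carbon and deliver hydrogen to C7 from the face of the one-atom oxygen bridge, anti to the ketal-bearing two-carbon bridge, which sets C7 with its hydroxymethyl group cis to the C13 ethyl group.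

Step 6
Reactants: 10 primary alcohol
Product: 11 tert-butyl{[(1S,2R,4R,6S)-2-ethyl-7,7-[(2R,3R)-butane-2,3-diyldioxy]-3,9-dioxabicyclo[4.2.1]nonan-4-yl]methoxy}diphenylsilane (tert-butyldiphenylsilyl ether of 10)
Conditions: TBDPSCl, imidazole, DMF, rt
Reagents that add atoms: tert-butyl(chloro)diphenylsilane, CC(C)(C)[Si](Cl)(c1ccccc1)c1ccccc1
Why: Silyl ether formation protects the C6 hydroxyl with a group that should survive acid hydrolysis, SmI2, zerovalent nickel and the Mitsunobu and Appel steps.

Step 7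
Reactants: 11 silyl ether ketal
Product: 12 (1S,2R,4R,6S)-4-{[tert-butyl(diphenyl)silyl]oxymethyl}-2-ethyl-3,9-dioxabicyclo[4.2.1]nonan-7-one
Conditions: TsOH·H2O (cat.), acetone/H2O, 55 °C
Reagents that add atoms: water, O
Why: Acid-catalysed ketal hydrolysis in wet acetone should unveil the C10 ketone, which is flanked by the bridgehead C9–O bond, without touching the silyl ether or the ring ethers.

Step 8
Reactants: 12 bridged α-alkoxy ketone
Product: 14 (2R,3S,8R)-8-{[tert-butyl(diphenyl)silyl]oxymethyl}-2-ethyl-3-hydroxy-3,4,7,8-tetrahydro-2H-oxocin-5-yl trifluoromethanesulfonate, via samarium enolate 13 (not isolated)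
Conditions: SmI2, THF/HMPA, −78 °C; then PhNTf2, −78 to 0 °C; aq. NH4Cl
Reagents that add atoms: N-phenylbis(trifluoromethanesulfonimide), FC(F)(F)S(=O)(=O)N(c1ccccc1)S(=O)(=O)C(F)(F)F
Why: Ketyl formation at C10 and scission of the bridgehead C9–O bond (SmI2 reductive cleavage of an α-alkoxy ketone, as in the oxa-ring openings of 7-oxabicyclo[2.2.1]heptan-2-ones) should open the bridge to the monocyclic oxocene as the regiodefined C9=C10 enolate 13, whose O-sulfonylation fixes the double bond position while the untouched C12–O bond keeps its configuration.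

Step 9
Reactants: 14 enol triflate
Product: 15 (2R,3S,8R)-8-{[tert-butyl(diphenyl)silyl]oxymethyl}-5-chloro-2-ethyl-3,4,7,8-tetrahydro-2H-oxocin-3-ol
Conditions: Ni(cod)2 (cat.), LiCl, DMA/THF, rt
Reagents that add atoms: lithium chloride, [Li+].[Cl-]
Why: Nickel-catalysed exchange of an enol triflate for chloride (oxidative addition, triflate–chloride metathesis, C–Cl reductive elimination) should give the ring vinyl chloride at the position and with the ring-cis geometry defined by the triflate.

Step 10
Reactants: 15 C12 alcohol (hydroxyl trans to ethyl)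
Product: 16 (2R,3R,8R)-8-{[tert-butyl(diphenyl)silyl]oxymethyl}-5-chloro-2-ethyl-3,4,7,8-tetrahydro-2H-oxocin-3-yl 4-nitrobenzoate
Conditions: 4-nitrobenzoic acid, PPh3, DIAD, toluene, 0 °C to rt
Reagents that add atoms: 4-nitrobenzoic acid, OC(=O)c1ccc(cc1)[N+](=O)[O-]
Why: Mitsunobu esterification should displace the alkoxyphosphonium at C12 by carboxylate with inversion, placing the oxygen cis to the ethyl group as needed for the later bromide displacement.

Step 11
Reactants: 16 4-nitrobenzoate
Product: 17 (2R,3R,8R)-8-{[tert-butyl(diphenyl)silyl]oxymethyl}-5-chloro-2-ethyl-3,4,7,8-tetrahydro-2H-oxocin-3-ol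
Conditions: K2CO3, MeOH, 0 °C
Reagents that add atoms: none
Why: Base-catalysed transesterification (methanolysis) of the activated aryl ester should free the inverted C12 alcohol without affecting the silyl ether or the vinyl chloride.

Step 12
Reactants: 17 inverted C12 alcohol (hydroxyl cis to ethyl)
Product: 18 tert-butyl{[(2R,3S,8R)-3-bromo-5-chloro-2-ethyl-3,4,7,8-tetrahydro-2H-oxocin-8-yl]methoxy}diphenylsilane
Conditions: CBr4, P(n-C8H17)3, toluene, 70 °C
Reagents that add atoms: carbon tetrabromide, BrC(Br)(Br)Br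
Why: Appel bromination should proceed by SN2 attack of bromide on the alkoxyphosphonium with inversion, giving the C12 bromide trans to the C13 ethyl group.

Step 13
Reactants: 18 silyl ether
Product: 19 [(2R,3S,8R)-3-bromo-5-chloro-2-ethyl-3,4,7,8-tetrahydro-2H-oxocin-8-yl]methanol
Conditions: HF·pyridine, pyridine/THF, 0 °C to rt
Reagents that add atoms: none
Why: Fluoride-mediated desilylation under buffered, weakly acidic conditions should free the C6 alcohol without elimination of the secondary bromide.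

Step 14
Reactants: 19 primary alcohol
Product: 20 (2R,3S,8R)-3-bromo-5-chloro-2-ethyl-3,4,7,8-tetrahydro-2H-oxocine-8-carbaldehyde
Conditions: Dess–Martin periodinane, NaHCO3, CH2Cl2, 0 °C
Reagents that add atoms: none
Why: Dess–Martin oxidation should give the α-alkoxy aldehyde under buffered conditions that avoid epimerisation at C7.

Step 15
Reactants: 20 aldehyde
Product: 22 (1S,2S)-1-[(2R,3S,8R)-3-bromo-5-chloro-2-ethyl-3,4,7,8-tetrahydro-2H-oxocin-8-yl]-2-chlorobut-3-en-1-ol, via diisopinocampheylborinate 21 (not isolated)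
Conditions: allyl chloride, LiN(c-C6H11)2, (+)-Ipc2BOMe, Et2O, −95 °C; BF3·OEt2; then 20, −95 °C; ethanolamine work-up
Reagents that add atoms: allyl chloride, C=CCCl
Why: Asymmetric (Z)-γ-chloroallylboration through a chair six-membered transition state, in which the Z geometry of the borane made in the flask should give the syn C5–Cl/C6–OH pair and the isopinocampheyl groups from (−)-α-pinene should direct attack to the re face of the aldehyde (6S, 5S) against the modest Felkin preference of the α-alkoxy aldehyde.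

Step 16
Reactants: 23 ethynyltriisopropylsilane; 24 1-bromoprop-1-ene (E/Z mixture)
Product: 25 triisopropyl(pent-3-en-1-yn-1-yl)silane (E/Z mixture)
Conditions: Pd(PPh3)2Cl2 (cat.), CuI (cat.), iPr2NH, THF, rt
Reagents that add atoms: none
Why: Sonogashira coupling of the terminal alkyne with the alkenyl bromide should give the conjugated enyne, whose alkene geometry is irrelevant because that alkene is cleaved in the metathesis.

Step 17
Reactants: 22 chlorohydrin with terminal alkene; 25 silyl enyne
Product: 26 (1S,2S,3Z)-1-[(2R,3S,8R)-3-bromo-5-chloro-2-ethyl-3,4,7,8-tetrahydro-2H-oxocin-8-yl]-2-chloro-6-(triisopropylsilyl)hex-3-en-5-yn-1-ol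
Conditions: second-generation Grubbs catalyst (cat.), 25 (excess), benzene, 60 °C
Reagents that add atoms: none
Why: Alkene–enyne cross-metathesis should be kinetically Z-selective because the alkynyl group avoids the N-heterocyclic carbene ligand in the ruthenacyclobutane, giving the 3Z-enyne with loss of propene while the trisubstituted ring chloroalkene stays inert.

Step 18
Reactants: 26 silyl enyne
Product: 27 (1S,2S,3Z)-1-[(2R,3S,8R)-3-bromo-5-chloro-2-ethyl-3,4,7,8-tetrahydro-2H-oxocin-8-yl]-2-chlorohex-3-en-5-yn-1-ol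
Conditions: TBAF, AcOH, THF, 0 °C
Reagents that add atoms: none
Why: Fluoride-induced protodesilylation of the alkynylsilane, buffered with acetic acid so that the syn-chlorohydrin should not close to the epoxide, releases the terminal alkyne of the target.

**Compound list**
1 | 3-chloropentan-2-one (racemic) | CCC(Cl)C(C)=O | starting material
2 | 3-methoxyfuran | COc1ccoc1 | starting material
3 | 1-ethyl-2-oxyallyl cation (2-oxidopent-1-en-3-ylium zwitterion) | CC[CH+]C([O-])=C | intermediate
4 | rac-(1S,2R,5S)-2-ethyl-6-methoxy-8-oxabicyclo[3.2.1]oct-6-en-3-one (ethyl anti to the oxygen bridge; the enantiomer drawn is the one carried on) | O=C1C[C@H]2C(OC)=C[C@H](O2)[C@H]1CC | intermediate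
5 | (2R,3R)-butane-2,3-diol | C[C@@H](O)[C@@H](C)O | starting material
6 | (1S,2R,5S)-2-ethyl-8-oxabicyclo[3.2.1]octane-3,6-dione 6-[(2R,3R)-butane-2,3-diyl] ketal | O=C1C[C@H]2C3(O[C@H](C)[C@@H](C)O3)C[C@H](O2)[C@H]1CC | intermediate
7 | (1S,2R,6S)-2-ethyl-3,9-dioxabicyclo[4.2.1]nonane-4,7-dione 7-[(2R,3R)-butane-2,3-diyl] ketal | O=C1C[C@H]2C3(O[C@H](C)[C@@H](C)O3)C[C@H](O2)[C@@H](CC)O1 | intermediate
8 | (1S,2R,6S)-2-ethyl-4-methylidene-3,9-dioxabicyclo[4.2.1]nonan-7-one (2R,3R)-butane-2,3-diyl ketal | C=C1C[C@H]2C3(O[C@H](C)[C@@H](C)O3)C[C@H](O2)[C@@H](CC)O1 | intermediate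
9 | 9-{[(1S,2R,4S,6S)-2-ethyl-7,7-[(2R,3R)-butane-2,3-diyldioxy]-3,9-dioxabicyclo[4.2.1]nonan-4-yl]methyl}-9-borabicyclo[3.3.1]nonane | C(B1C2CCCC1CCC2)[C@H]3C[C@H]4C5(O[C@H](C)[C@@H](C)O5)C[C@H](O4)[C@@H](CC)O3 | intermediate
10 | [(1S,2R,4R,6S)-2-ethyl-7,7-[(2R,3R)-butane-2,3-diyldioxy]-3,9-dioxabicyclo[4.2.1]nonan-4-yl]methanol | OC[C@H]1C[C@H]2C3(O[C@H](C)[C@@H](C)O3)C[C@H](O2)[C@@H](CC)O1 | intermediate
11 | tert-butyl{[(1S,2R,4R,6S)-2-ethyl-7,7-[(2R,3R)-butane-2,3-diyldioxy]-3,9-dioxabicyclo[4.2.1]nonan-4-yl]methoxy}diphenylsilane | CC(C)(C)[Si](c1ccccc1)(c2ccccc2)OC[C@H]3C[C@H]4C5(O[C@H](C)[C@@H](C)O5)C[C@H](O4)[C@@H](CC)O3 | intermediate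
12 | (1S,2R,4R,6S)-4-{[tert-butyl(diphenyl)silyl]oxymethyl}-2-ethyl-3,9-dioxabicyclo[4.2.1]nonan-7-one | CC(C)(C)[Si](c1ccccc1)(c2ccccc2)OC[C@H]3C[C@H]4C(=O)C[C@H](O4)[C@@H](CC)O3 | intermediate
13 | ring-opened trivalent samarium enolate and alkoxide (C9=C10 enolate, C12 alkoxide) | CC(C)(C)[Si](c1ccccc1)(c2ccccc2)OC[C@H]3C/C=C(/O[Sm](I)I)C[C@H](O[Sm](I)I)[C@@H](CC)O3 | intermediate
14 | (2R,3S,8R)-8-{[tert-butyl(diphenyl)silyl]oxymethyl}-2-ethyl-3-hydroxy-3,4,7,8-tetrahydro-2H-oxocin-5-yl trifluoromethanesulfonate (ring alkene cis) | CC(C)(C)[Si](c1ccccc1)(c2ccccc2)OC[C@H]3C/C=C(/OS(=O)(=O)C(F)(F)F)C[C@H](O)[C@@H](CC)O3 | intermediate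
15 | (2R,3S,8R)-8-{[tert-butyl(diphenyl)silyl]oxymethyl}-5-chloro-2-ethyl-3,4,7,8-tetrahydro-2H-oxocin-3-ol (hydroxyl trans to ethyl) | CC(C)(C)[Si](c1ccccc1)(c2ccccc2)OC[C@H]3C/C=C(/Cl)C[C@H](O)[C@@H](CC)O3 | intermediate
16 | (2R,3R,8R)-8-{[tert-butyl(diphenyl)silyl]oxymethyl}-5-chloro-2-ethyl-3,4,7,8-tetrahydro-2H-oxocin-3-yl 4-nitrobenzoate | CC(C)(C)[Si](c1ccccc1)(c2ccccc2)OC[C@H]3C/C=C(/Cl)C[C@@H](OC(=O)c4ccc(cc4)[N+](=O)[O-])[C@@H](CC)O3 | intermediate
17 | (2R,3R,8R)-8-{[tert-butyl(diphenyl)silyl]oxymethyl}-5-chloro-2-ethyl-3,4,7,8-tetrahydro-2H-oxocin-3-ol (hydroxyl cis to ethyl) | CC(C)(C)[Si](c1ccccc1)(c2ccccc2)OC[C@H]3C/C=C(/Cl)C[C@@H](O)[C@@H](CC)O3 | intermediate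
18 | tert-butyl{[(2R,3S,8R)-3-bromo-5-chloro-2-ethyl-3,4,7,8-tetrahydro-2H-oxocin-8-yl]methoxy}diphenylsilane | CC(C)(C)[Si](c1ccccc1)(c2ccccc2)OC[C@H]3C/C=C(/Cl)C[C@H](Br)[C@@H](CC)O3 | intermediate
19 | [(2R,3S,8R)-3-bromo-5-chloro-2-ethyl-3,4,7,8-tetrahydro-2H-oxocin-8-yl]methanol | OC[C@H]1C/C=C(/Cl)C[C@H](Br)[C@@H](CC)O1 | intermediate
20 | (2R,3S,8R)-3-bromo-5-chloro-2-ethyl-3,4,7,8-tetrahydro-2H-oxocine-8-carbaldehyde | O=C[C@H]1C/C=C(/Cl)C[C@H](Br)[C@@H](CC)O1 | intermediate
21 | diisopinocampheylborinic ester of 22 (boron on the C6 oxygen) | C=C[C@H](Cl)[C@@H](OB([C@H]2C[C@H]3C[C@@H]([C@@H]2C)C3(C)C)[C@H]4C[C@H]5C[C@@H]([C@@H]4C)C5(C)C)[C@H]1C/C=C(/Cl)C[C@H](Br)[C@@H](CC)O1 | intermediate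
22 | (1S,2S)-1-[(2R,3S,8R)-3-bromo-5-chloro-2-ethyl-3,4,7,8-tetrahydro-2H-oxocin-8-yl]-2-chlorobut-3-en-1-ol | C=C[C@H](Cl)[C@@H](O)[C@H]1C/C=C(/Cl)C[C@H](Br)[C@@H](CC)O1 | intermediate
23 | ethynyltriisopropylsilane | C#C[Si](C(C)C)(C(C)C)C(C)C | starting material
24 | 1-bromoprop-1-ene (E/Z mixture) | CC=CBr | starting material
25 | triisopropyl(pent-3-en-1-yn-1-yl)silane (E/Z mixture) | CC=CC#C[Si](C(C)C)(C(C)C)C(C)C | intermediate
26 | (1S,2S,3Z)-1-[(2R,3S,8R)-3-bromo-5-chloro-2-ethyl-3,4,7,8-tetrahydro-2H-oxocin-8-yl]-2-chloro-6-(triisopropylsilyl)hex-3-en-5-yn-1-ol | CC(C)[Si](C(C)C)(C(C)C)C#C/C=C\[C@H](Cl)[C@@H](O)[C@H]1C/C=C(/Cl)C[C@H](Br)[C@@H](CC)O1 | intermediate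
27 | (1S,2S,3Z)-1-[(2R,3S,8R)-3-bromo-5-chloro-2-ethyl-3,4,7,8-tetrahydro-2H-oxocin-8-yl]-2-chlorohex-3-en-5-yn-1-ol, (3Z,5S,6S,7R,12S,13R) in chain numbering | C#C/C=C\[C@H](Cl)[C@@H](O)[C@H]1C/C=C(/Cl)C[C@H](Br)[C@@H](CC)O1 | target

**Totals**
Total step count: 18. Longest linear sequence: 17 steps (steps 1–15, 17, 18; step 16 makes the metathesis partner).

**Steps most likely to fail**

Step 1. The electron-rich furan may lose a proton from the first-formed adduct (substitution at furan C2) or close at the methoxy-bearing carbon instead of closing the seven-membered ring. The fallback sets out from 1 and comes back at 4. Compound 1 and commercial 3-bromofuran, a less nucleophilic diene that should react in a more concerted way, would give under the same base-mediated conditions rac-6-bromo-2-ethyl-8-oxabicyclo[3.2.1]oct-6-en-3-one F1, to be separated from any regioisomer. Miyaura borylation (B2pin2, Pd(dppf)Cl2, KOAc, dioxane, 80 °C) would give the alkenyl pinacol boronate F2. Cu(OAc)2-promoted Chan–Lam coupling of F2 with methanol (Et3N, air, rt) would install the methyl enol ether and return rac-4.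

Step 8. O-Sulfonylation of the samarium enolate may be slow, so that it is protonated on work-up; the β-hydroxy ketone then loses the regiochemical information or dehydrates. The fallback sets out from 12 and comes back at 14. SmI2 cleavage followed by a Me3SiCl/Et3N quench would give the bis(trimethylsilyl) compound F3 (silyl enol ether at C9=C10, silyl ether at C12). MeLi (THF, 0 °C) would cleave only the enol silyl ether to the lithium enolate, which PhNTf2 converts into the enol triflate trimethylsilyl ether F4. PPTS in MeOH (0 °C) would remove the trimethylsilyl ether to give 14.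

Step 15. Facial selectivity may erode because the reagent works against the Felkin preference of the α-alkoxy aldehyde, and the chlorohydrin may close to the epoxide on work-up. The fallback sets out from 20 and comes back at 22. An Evans syn-aldol reaction of 20 with the dibutylboron enolate of (R)-4-benzyl-3-(chloroacetyl)oxazolidin-2-one (Bu2BOTf, iPr2NEt, CH2Cl2, −78 °C) would give the syn α-chloro-β-hydroxy imide F5 under auxiliary control. LiBH4 (THF, H2O, 0 °C) would remove the auxiliary to give the chloro diol F6. Selective oxidation of the primary hydroxyl (TEMPO, PhI(OAc)2) would give the β-hydroxy-α-chloro aldehyde F7. Non-basic Takai methylenation (Zn, CH2Br2, TiCl4, THF) would return 22.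

**Further compounds**
F1 | step 1 | rac-6-bromo-2-ethyl-8-oxabicyclo[3.2.1]oct-6-en-3-one (ethyl anti to the oxygen bridge) | O=C1C[C@H]2C(Br)=C[C@H](O2)[C@H]1CC
F2 | step 1 | rac-2-ethyl-6-(4,4,5,5-tetramethyl-1,3,2-dioxaborolan-2-yl)-8-oxabicyclo[3.2.1]oct-6-en-3-one | O=C1C[C@H]2C(B3OC(C)(C)C(C)(C)O3)=C[C@H](O2)[C@H]1CC
F3 | step 8 | bis(trimethylsilyl) derivative of the ring-opened oxocene (C10 trimethylsilyl enol ether, C12 trimethylsilyl ether) | CC(C)(C)[Si](c1ccccc1)(c2ccccc2)OC[C@H]3C/C=C(/O[Si](C)(C)C)C[C@H](O[Si](C)(C)C)[C@@H](CC)O3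
F4 | step 8 | C12 trimethylsilyl ether of enol triflate 14 | CC(C)(C)[Si](c1ccccc1)(c2ccccc2)OC[C@H]3C/C=C(/OS(=O)(=O)C(F)(F)F)C[C@H](O[Si](C)(C)C)[C@@H](CC)O3
F5 | step 15 | (R)-4-benzyl-3-{(2R,3S)-2-chloro-3-hydroxy-3-[(2R,3S,8R)-3-bromo-5-chloro-2-ethyl-3,4,7,8-tetrahydro-2H-oxocin-8-yl]propanoyl}oxazolidin-2-one (syn) | O=C(N1[C@H](Cc2ccccc2)COC1=O)[C@H](Cl)[C@@H](O)[C@H]3C/C=C(/Cl)C[C@H](Br)[C@@H](CC)O3
F6 | step 15 | (1S,2S)-2-chloro-1-[(2R,3S,8R)-3-bromo-5-chloro-2-ethyl-3,4,7,8-tetrahydro-2H-oxocin-8-yl]propane-1,3-diol (syn) | OC[C@H](Cl)[C@@H](O)[C@H]1C/C=C(/Cl)C[C@H](Br)[C@@H](CC)O1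
F7 | step 15 | (2R,3S)-2-chloro-3-hydroxy-3-[(2R,3S,8R)-3-bromo-5-chloro-2-ethyl-3,4,7,8-tetrahydro-2H-oxocin-8-yl]propanal (syn) | O=C[C@H](Cl)[C@@H](O)[C@H]1C/C=C(/Cl)C[C@H](Br)[C@@H](CC)O1
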